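**Plan**

1. Retrosynthetic cuts (ring numbered as in the target: C1 ketone, C2=C3, C4 carbinol, C5/C6 epoxide, C6 carrying farnesyl C1′): the ester C–O bond between the ring CH2O and the glutarate; the two epoxide C–O bonds, back to a C5=C6 alkene and a C4 ketone; the C6–C1′ bond to the farnesyl chain.
2. Enabling feature: at the quinone-monoketal level C6 is the bromine-bearing β-carbon of the C4=O/C5=C6 enone in a cyclohexa-2,5-dienone ring, next to the C1 ketal. This vinylogous acyl bromide is entered readily by zerovalent palladium, so the whole C15 chain is joined in one convergent step at the carbon that later becomes the fully substituted epoxide carbon.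
3. Forward order: the arene is dearomatised to the six-membered dienone ring; the farnesyl chain is joined (step 5); the protected glutarate is esterified on; C4=O is reduced; C5=C6 is epoxidised (three-membered ring); ketal and SEM ester are removed together.
4. Stereochemistry: C4 from (R)-CBS reduction; C5 and C6 from C4–OH-directed VO(acac)2/t-BuOOH epoxidation (oxygen syn to OH); the glutarate centre from (R)-mevalonolactone (same geometry, descriptor becomes S when the arm priorities swap in the last step); 2E,6E from farnesyl chloride.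

Key step: step 5

Remark: ring carbons are numbered as in the target throughout the Why lines; compounds 1, 5 and 8 are taken as purchasable.

**Route**

Step 1
Reactants: 1 4-bromo-2,5-dimethoxybenzaldehyde
Product: 2 4-bromo-2-hydroxy-5-methoxybenzaldehyde
Conditions: BCl3 (1.2 equiv), CH2Cl2, 0 °C to rt; then H2O
Reagents that add atoms: none
Why: Chelation of BCl3 between the aldehyde oxygen and the ortho methoxy oxygen activates only that methyl ether for chloride attack (chelation-controlled Lewis-acid O-demethylation), so the methoxy group that later becomes the C1 ketal survives.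

Step 2
Reactants: 2 4-bromo-2-hydroxy-5-methoxybenzaldehyde
Product: 3 5-bromo-2-(hydroxymethyl)-4-methoxyphenol
Conditions: NaBH4, MeOH/THF, 0 °C
Reagents that add atoms: none
Why: Borohydride reduction of the aryl aldehyde is fast and leaves the aryl bromide and the methyl ether untouched, giving the primary alcohol needed for the ester.

Step 3
Reactants: 3 5-bromo-2-(hydroxymethyl)-4-methoxyphenol
Product: 4 5-bromo-2-(hydroxymethyl)-4,4-dimethoxycyclohexa-2,5-dien-1-one
Conditions: PhI(OAc)2 (1.1 equiv), MeOH, 0 °C; NaHCO3 quench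
Reagents that add atoms: methanol (CO)
Why: Trivalent-iodine oxidative dearomatisation of a para-methoxyphenol in methanol traps the phenoxonium ion at the methoxy-bearing carbon, so the quinone monoketal forms regiospecifically with C4 as ketone, C1 as ketal and bromine on C6.

Step 4
Reactants: 5 (2E,6E)-farnesyl chloride
Product: 6 tributyl[(2E,6E)-3,7,11-trimethyldodeca-2,6,10-trien-1-yl]stannane
Conditions: Bu3SnH, LiN(i-Pr)2, THF, 0 °C; then 5, −78 °C to rt
Reagents that add atoms: tributyltin hydride (CCCC[SnH](CCCC)CCCC)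
Why: SN2 displacement of the primary allylic chloride by tributylstannyllithium occurs at C1′ without allylic transposition, so the 2E,6E geometry is carried into the allylstannane.

Step 5
Reactants: 4 5-bromo-2-(hydroxymethyl)-4,4-dimethoxycyclohexa-2,5-dien-1-one; 6 tributyl[(2E,6E)-3,7,11-trimethyldodeca-2,6,10-trien-1-yl]stannane
Product: 7 2-(hydroxymethyl)-4,4-dimethoxy-5-[(2E,6E)-3,7,11-trimethyldodeca-2,6,10-trien-1-yl]cyclohexa-2,5-dien-1-one
Conditions: Pd2(dba)3 (2.5 mol %), AsPh3 (20 mol %), NMP, 40 °C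
Reagents that add atoms: none
Why: Zerovalent palladium inserts into the C6–Br bond of 4, which is activated as a vinylogous acyl bromide (β-carbon of the C4=O/C5=C6 enone); bromide-for-allyl transmetalation with 6 gives a dienonyl(η3-farnesyl)palladium species, and reductive elimination forms the C6–C1′ bond and returns the catalyst. The closest known reaction type is the Migita–Kosugi–Stille coupling of β-halo enones with allylstannanes. No ring is closed and no stereocentre is formed; the step places the whole C15 chain on the most hindered ring carbon, the one flanked by the quaternary ketal carbon C1, which step 10 turns into the fully substituted epoxide carbon. The selectivity needed is attachment through C1′ rather than C3′ with retention of the 2′E geometry, and it should be secured because reductive elimination from the syn-η3-allyl complex occurs at its unsubstituted terminus, all the more so against a hindered C6. The free primary hydroxyl of 4 is a poor leaving group, so no competing allylpalladium forms on the ring side (the reason the coupling precedes esterification), and the ketal survives the neutral medium.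

Step 6
Reactants: 8 (R)-mevalonolactone
Product: 10 2-(trimethylsilyl)ethoxymethyl (3R)-3,5-dihydroxy-3-methylpentanoate, via potassium (R)-mevalonate 9 (not isolated)
Conditions: KOH (1.0 equiv), H2O, rt, then lyophilise; SEMCl (1.05 equiv), DMF, 0 °C
Reagents that add atoms: potassium hydroxide ([K+].[OH-]); 2-(trimethylsilyl)ethoxymethyl chloride (C[Si](C)(C)CCOCCl)
Why: Saponification opens the lactone to the carboxylate, which is O-alkylated by the reactive α-chloro ether (carboxylate alkylation) faster than the neutral hydroxyl groups, and the tertiary stereocentre of 8 is not touched.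

Step 7
Reactants: 10 2-(trimethylsilyl)ethoxymethyl (3R)-3,5-dihydroxy-3-methylpentanoate
Product: 11 (3R)-3-hydroxy-3-methyl-5-oxo-5-{[2-(trimethylsilyl)ethoxy]methoxy}pentanoic acid
Conditions: TEMPO (2,2,6,6-tetramethylpiperidin-1-oxyl, 20 mol %), PhI(OAc)2 (2.2 equiv), MeCN/H2O 1:1, 0 °C to rt; crude 10 used at once
Reagents that add atoms: water (O)
Why: Oxoammonium oxidation (TEMPO/PhI(OAc)2) takes the primary alcohol through the aldehyde hydrate to the carboxylic acid, while the tertiary alcohol cannot be oxidised and prompt oxidation removes the hydroxyl that could relactonise.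

Step 8
Reactants: 7 2-(hydroxymethyl)-4,4-dimethoxy-5-[(2E,6E)-3,7,11-trimethyldodeca-2,6,10-trien-1-yl]cyclohexa-2,5-dien-1-one; 11 (3R)-3-hydroxy-3-methyl-5-oxo-5-{[2-(trimethylsilyl)ethoxy]methoxy}pentanoic acid
Product: 12 1-{[3,3-dimethoxy-6-oxo-4-[(2E,6E)-farnesyl]cyclohexa-1,4-dien-1-yl]methyl} 5-{[2-(trimethylsilyl)ethoxy]methyl} (3R)-3-hydroxy-3-methylpentanedioate
Conditions: EDC·HCl (1.3 equiv), DMAP (4-dimethylaminopyridine, 0.1 equiv), CH2Cl2, 0 °C
Reagents that add atoms: none
Why: Steglich carbodiimide esterification acylates the only hydroxyl of 7, the primary allylic one, while the hindered tertiary β-hydroxyl of 11 does not compete.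

Step 9
Reactants: 12 1-{[3,3-dimethoxy-6-oxo-4-[(2E,6E)-farnesyl]cyclohexa-1,4-dien-1-yl]methyl} 5-{[2-(trimethylsilyl)ethoxy]methyl} (3R)-3-hydroxy-3-methylpentanedioate
Product: 13 1-{[(6S)-6-hydroxy-3,3-dimethoxy-4-[(2E,6E)-farnesyl]cyclohexa-1,4-dien-1-yl]methyl} 5-{[2-(trimethylsilyl)ethoxy]methyl} (3R)-3-hydroxy-3-methylpentanedioate
Conditions: (R)-2-methyl-CBS-oxazaborolidine (0.3 equiv), catecholborane (3 equiv), toluene, −78 °C; MeOH, then pH 7 buffer; used without storage
Reagents that add atoms: none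
Why: In this Corey–Bakshi–Shibata reduction the (R)-oxazaborolidine should bind the C4 ketone anti to its larger flank (the CH2O-substituted C3) and deliver hydride to one face, setting C4 as S here (R once C5 is oxygenated), and catecholborane at −78 °C reduces neither the esters nor the farnesyl alkenes.

Step 10
Reactants: 13 1-{[(6S)-6-hydroxy-3,3-dimethoxy-4-[(2E,6E)-farnesyl]cyclohexa-1,4-dien-1-yl]methyl} 5-{[2-(trimethylsilyl)ethoxy]methyl} (3R)-3-hydroxy-3-methylpentanedioate
Product: 14 1-{[(1R,5R,6R)-5-hydroxy-2,2-dimethoxy-1-[(2E,6E)-farnesyl]-7-oxabicyclo[4.1.0]hept-3-en-4-yl]methyl} 5-{[2-(trimethylsilyl)ethoxy]methyl} (3R)-3-hydroxy-3-methylpentanedioate (bicycle numbered as in the target)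
Conditions: VO(acac)2 (5 mol %), t-BuOOH (1.2 equiv, decane), CH2Cl2, 0 °C
Reagents that add atoms: tert-butyl hydroperoxide (CC(C)(C)OO)
Why: In this vanadium-catalysed hydroxyl-directed epoxidation the vanadate ester of the C4 hydroxyl delivers oxygen to the same face, setting C5 and C6 cis to C4–OH with farnesyl on the opposite face; the isolated farnesyl alkenes lack a directing group, and C5=C6 should be preferred over C2=C3 because the latter is deactivated by its allylic acyloxy group.

Step 11
Reactants: 14 1-{[(1R,5R,6R)-5-hydroxy-2,2-dimethoxy-1-[(2E,6E)-farnesyl]-7-oxabicyclo[4.1.0]hept-3-en-4-yl]methyl} 5-{[2-(trimethylsilyl)ethoxy]methyl} (3R)-3-hydroxy-3-methylpentanedioate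
Product: 15 (3S)-3-hydroxy-5-{[(1R,5R,6R)-5-hydroxy-2-oxo-1-[(2E,6E)-3,7,11-trimethyldodeca-2,6,10-trien-1-yl]-7-oxabicyclo[4.1.0]hept-3-en-4-yl]methoxy}-3-methyl-5-oxopentanoic acid
Conditions: 48 % aq. HF/MeCN 1:19, 0 °C to rt
Reagents that add atoms: water (O)
Why: Dilute aqueous HF hydrolyses the allylic dimethyl ketal to the enone (acetal hydrolysis) and cleaves the SEM ester by fluoride attack at silicon with loss of ethene and formaldehyde, under conditions that the epoxide, the allylic ester and the trisubstituted alkenes should tolerate.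

**Compound list**

1 | 4-bromo-2,5-dimethoxybenzaldehyde | O=Cc1cc(OC)c(Br)cc1OC | starting material
2 | 4-bromo-2-hydroxy-5-methoxybenzaldehyde | O=Cc1cc(OC)c(Br)cc1O | intermediate
3 | 5-bromo-2-(hydroxymethyl)-4-methoxyphenol | OCc1cc(OC)c(Br)cc1O | intermediate
4 | 5-bromo-2-(hydroxymethyl)-4,4-dimethoxycyclohexa-2,5-dien-1-one | O=C1C=C(Br)C(OC)(OC)C=C1CO | intermediate
5 | (2E,6E)-farnesyl chloride [(2E,6E)-1-chloro-3,7,11-trimethyldodeca-2,6,10-triene] | CC(C)=CCC/C(C)=C/CC/C(C)=C/CCl | starting material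
6 | tributyl[(2E,6E)-3,7,11-trimethyldodeca-2,6,10-trien-1-yl]stannane | CC(C)=CCC/C(C)=C/CC/C(C)=C/C[Sn](CCCC)(CCCC)CCCC | intermediate
7 | 2-(hydroxymethyl)-4,4-dimethoxy-5-[(2E,6E)-3,7,11-trimethyldodeca-2,6,10-trien-1-yl]cyclohexa-2,5-dien-1-one | CC(C)=CCC/C(C)=C/CC/C(C)=C/CC1=CC(=O)C(CO)=CC1(OC)OC | intermediate
8 | (R)-mevalonolactone [(4R)-4-hydroxy-4-methyloxan-2-one] | C[C@]1(O)CC(=O)OCC1 | starting material
9 | potassium (R)-mevalonate [potassium (3R)-3,5-dihydroxy-3-methylpentanoate] | OCC[C@@](C)(O)CC(=O)[O-].[K+] | intermediate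
10 | 2-(trimethylsilyl)ethoxymethyl (3R)-3,5-dihydroxy-3-methylpentanoate | OCC[C@@](C)(O)CC(=O)OCOCC[Si](C)(C)C | intermediate
11 | (3R)-3-hydroxy-3-methyl-5-oxo-5-{[2-(trimethylsilyl)ethoxy]methoxy}pentanoic acid | OC(=O)C[C@@](C)(O)CC(=O)OCOCC[Si](C)(C)C | intermediate
12 | 1-{[3,3-dimethoxy-6-oxo-4-[(2E,6E)-farnesyl]cyclohexa-1,4-dien-1-yl]methyl} 5-{[2-(trimethylsilyl)ethoxy]methyl} (3R)-3-hydroxy-3-methylpentanedioate | CC(C)=CCC/C(C)=C/CC/C(C)=C/CC1=CC(=O)C(COC(=O)C[C@@](C)(O)CC(=O)OCOCC[Si](C)(C)C)=CC1(OC)OC | intermediate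
13 | 1-{[(6S)-6-hydroxy-3,3-dimethoxy-4-[(2E,6E)-farnesyl]cyclohexa-1,4-dien-1-yl]methyl} 5-{[2-(trimethylsilyl)ethoxy]methyl} (3R)-3-hydroxy-3-methylpentanedioate | CC(C)=CCC/C(C)=C/CC/C(C)=C/CC1=C[C@H](O)C(COC(=O)C[C@@](C)(O)CC(=O)OCOCC[Si](C)(C)C)=CC1(OC)OC | intermediate
14 | 1-{[(1R,5R,6R)-5-hydroxy-2,2-dimethoxy-1-[(2E,6E)-farnesyl]-7-oxabicyclo[4.1.0]hept-3-en-4-yl]methyl} 5-{[2-(trimethylsilyl)ethoxy]methyl} (3R)-3-hydroxy-3-methylpentanedioate | CC(C)=CCC/C(C)=C/CC/C(C)=C/C[C@@]12O[C@@H]1[C@H](O)C(COC(=O)C[C@@](C)(O)CC(=O)OCOCC[Si](C)(C)C)=CC2(OC)OC | intermediate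
15 | (3S)-3-hydroxy-5-{[(1R,5R,6R)-5-hydroxy-2-oxo-1-[(2E,6E)-3,7,11-trimethyldodeca-2,6,10-trien-1-yl]-7-oxabicyclo[4.1.0]hept-3-en-4-yl]methoxy}-3-methyl-5-oxopentanoic acid | CC(C)=CCC/C(C)=C/CC/C(C)=C/C[C@@]12O[C@@H]1[C@H](O)C(COC(=O)C[C@@](C)(O)CC(=O)O)=CC2=O | target

**Totals**

Total step count: 11. Longest linear sequence: 8 steps (steps 1, 2, 3, 5, 8, 9, 10, 11).

**Steps most likely to fail**

Step 5 (key step). What may go wrong: loss of control over the allyl terminus in the reductive elimination (bond formation at C3′ instead of C1′), partial E/Z scrambling of the 2′ alkene through η3–η1 interconversion, or protodestannylation of 6 outpacing a slow insertion at the hindered carbon. The fallback moves the carbon–carbon bond formation to the arene stage, where an arylcopper attacks the allylic bromide cleanly at C1′. It sets out from 3 and returns at 7. Phenol 3 is protected with 2,2-dimethoxypropane and pyridinium p-toluenesulfonate as the acetonide 7-bromo-6-methoxy-2,2-dimethyl-4H-1,3-benzodioxine F1. Bromine–lithium exchange with n-BuLi in THF at −78 °C gives (6-methoxy-2,2-dimethyl-4H-1,3-benzodioxin-7-yl)lithium F2, and CuBr·SMe2 converts it into the arylcopper (6-methoxy-2,2-dimethyl-4H-1,3-benzodioxin-7-yl)copper F3. Purchased (2E,6E)-farnesyl bromide then alkylates it by SN2 to give 6-methoxy-2,2-dimethyl-7-[(2E,6E)-farnesyl]-4H-1,3-benzodioxine F4. Mild acid (pyridinium p-toluenesulfonate, MeOH/H2O) removes the acetonide to give 2-(hydroxymethyl)-4-methoxy-5-[(2E,6E)-farnesyl]phenol F5, and PhI(OAc)2 in MeOH oxidises F5 to 7.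

Step 9. What may go wrong: poor facial discrimination because both flanks of the C4 ketone are sp2 carbons, and acid-promoted loss of methanol with aromatisation of the dienol during work-up. The fallback replaces reagent-controlled reduction by an unselective reduction followed by enzymatic kinetic resolution. It sets out from 12 and returns at 13. Luche reduction (NaBH4, CeCl3·7H2O, MeOH, −78 °C) gives 13 together with its carbinol epimer, the (6R)-hydroxy diastereomer of 13, F6. Burkholderia cepacia lipase (Amano PS) with vinyl acetate in tert-butyl methyl ether should acylate the (6R)-alcohol preferentially, following the usual empirical preference of lipases for that configuration, to give its acetate, the (6R)-acetoxy ester F7. Unreacted 13 is then separated by chromatography on base-washed silica.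

Step 10. What may go wrong: insufficient discrimination between the two ring alkenes that both flank the directing hydroxyl (oxygen delivery to C2=C3), and Lewis-acid-promoted loss of methanol with aromatisation of the dienol. The fallback changes the oxidation level of the primary carbon so that C2=C3 becomes an enal alkene, inert to the electrophilic vanadium peroxide, and installs the glutarate afterwards. It sets out from 7 and returns at 14. CBS reduction of 7 under the conditions of step 9 gives (1S)-2-(hydroxymethyl)-4,4-dimethoxy-5-[(2E,6E)-farnesyl]cyclohexa-2,5-dien-1-ol F8. TEMPO/PhI(OAc)2 in NaHCO3-buffered CH2Cl2 oxidises only the primary allylic alcohol to (6S)-6-hydroxy-3,3-dimethoxy-4-[(2E,6E)-farnesyl]cyclohexa-1,4-diene-1-carbaldehyde F9. VO(acac)2/t-BuOOH then epoxidises the only electron-rich allylic alkene, C5=C6, to (1R,5R,6R)-5-hydroxy-2,2-dimethoxy-1-[(2E,6E)-farnesyl]-7-oxabicyclo[4.1.0]hept-3-ene-4-carbaldehyde F10. NaBH4/CeCl3·7H2O at −78 °C reduces the aldehyde to (1R,5R,6R)-4-(hydroxymethyl)-2,2-dimethoxy-1-[(2E,6E)-farnesyl]-7-oxabicyclo[4.1.0]hept-3-en-5-ol F11. Acid 11 with EDC·HCl and catalytic DMAP at −20 °C acylates the primary hydroxyl of F11 in preference to the hindered secondary one, giving 14.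

**Further compounds**

F1 | step 5 | 7-bromo-6-methoxy-2,2-dimethyl-4H-1,3-benzodioxine | COc1cc2COC(C)(C)Oc2cc1Br
F2 | step 5 | (6-methoxy-2,2-dimethyl-4H-1,3-benzodioxin-7-yl)lithium | COc1cc2COC(C)(C)Oc2cc1[Li]
F3 | step 5 | (6-methoxy-2,2-dimethyl-4H-1,3-benzodioxin-7-yl)copper | COc1cc2COC(C)(C)Oc2cc1[Cu]
F4 | step 5 | 6-methoxy-2,2-dimethyl-7-[(2E,6E)-3,7,11-trimethyldodeca-2,6,10-trien-1-yl]-4H-1,3-benzodioxine | CC(C)=CCC/C(C)=C/CC/C(C)=C/Cc1cc2OC(C)(C)OCc2cc1OC
F5 | step 5 | 2-(hydroxymethyl)-4-methoxy-5-[(2E,6E)-3,7,11-trimethyldodeca-2,6,10-trien-1-yl]phenol | CC(C)=CCC/C(C)=C/CC/C(C)=C/Cc1cc(O)c(CO)cc1OC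
F6 | step 9 | 1-{[(6R)-6-hydroxy-3,3-dimethoxy-4-[(2E,6E)-farnesyl]cyclohexa-1,4-dien-1-yl]methyl} 5-{[2-(trimethylsilyl)ethoxy]methyl} (3R)-3-hydroxy-3-methylpentanedioate | CC(C)=CCC/C(C)=C/CC/C(C)=C/CC1=C[C@@H](O)C(COC(=O)C[C@@](C)(O)CC(=O)OCOCC[Si](C)(C)C)=CC1(OC)OC
F7 | step 9 | 1-{[(6R)-6-acetoxy-3,3-dimethoxy-4-[(2E,6E)-farnesyl]cyclohexa-1,4-dien-1-yl]methyl} 5-{[2-(trimethylsilyl)ethoxy]methyl} (3R)-3-hydroxy-3-methylpentanedioate | CC(C)=CCC/C(C)=C/CC/C(C)=C/CC1=C[C@@H](OC(C)=O)C(COC(=O)C[C@@](C)(O)CC(=O)OCOCC[Si](C)(C)C)=CC1(OC)OC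
F8 | step 10 | (1S)-2-(hydroxymethyl)-4,4-dimethoxy-5-[(2E,6E)-3,7,11-trimethyldodeca-2,6,10-trien-1-yl]cyclohexa-2,5-dien-1-ol | CC(C)=CCC/C(C)=C/CC/C(C)=C/CC1=C[C@H](O)C(CO)=CC1(OC)OC
F9 | step 10 | (6S)-6-hydroxy-3,3-dimethoxy-4-[(2E,6E)-3,7,11-trimethyldodeca-2,6,10-trien-1-yl]cyclohexa-1,4-diene-1-carbaldehyde | CC(C)=CCC/C(C)=C/CC/C(C)=C/CC1=C[C@H](O)C(C=O)=CC1(OC)OC
F10 | step 10 | (1R,5R,6R)-5-hydroxy-2,2-dimethoxy-1-[(2E,6E)-3,7,11-trimethyldodeca-2,6,10-trien-1-yl]-7-oxabicyclo[4.1.0]hept-3-ene-4-carbaldehyde | CC(C)=CCC/C(C)=C/CC/C(C)=C/C[C@@]12O[C@@H]1[C@H](O)C(C=O)=CC2(OC)OC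
F11 | step 10 | (1R,5R,6R)-4-(hydroxymethyl)-2,2-dimethoxy-1-[(2E,6E)-3,7,11-trimethyldodeca-2,6,10-trien-1-yl]-7-oxabicyclo[4.1.0]hept-3-en-5-ol | CC(C)=CCC/C(C)=C/CC/C(C)=C/C[C@@]12O[C@@H]1[C@H](O)C(CO)=CC2(OC)OC
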